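## Retrosynthetic overview

1. The hydroquinone is made last: both silyl ethers are removed, then the 2,6-disubstituted phenol is oxidised at its free para position and the quinone is reduced.
2. Key disconnection C5–C6 (side chain numbered from the arene): the (5S)-allylic carbinol comes from an enantioenriched α-lithiated homoallylic N,N-diisopropylcarbamate (a chiral α-oxy carbanion) and an (E)-alkenyl pinacol boronate, by 1,2-metallate shift and C–B oxidation.
3. Arene-side fragment (C1–C5): but-3-yn-1-ol → carbamate → Zr-catalysed methylalumination/formaldehyde → ortho-allylation of o-cresol → aryl silyl ether.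
4. Chain fragment (C6–C16): (E)-geranylacetone → terminal alkyne → SeO2 ω-hydroxylation → silyl ether → methylalumination/borylation.
5. Rings: none is built; the benzene ring is bought as o-cresol and only raised to the hydroquinone oxidation level in the final step.

Assumption: (5E)-geranylacetone is used as the single E isomer and (+)-sparteine is bought as such; both are commercial.

## Route

Step 1
Reactants: 1 but-3-yn-1-ol
Product: 2 but-3-yn-1-yl N,N-diisopropylcarbamate
Conditions: iPr2NCOCl (1.2 equiv), Et3N (1.3 equiv), DMAP (5 mol %), CH2Cl2, reflux, 24 h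
Reagents that add atoms: N,N-diisopropylcarbamoyl chloride, CC(C)N(C(C)C)C(Cl)=O
Why: O-carbamoylation (acyl substitution) of the primary alcohol installs the hindered Hoppe-type carbamate that later directs and stabilises α-lithiation.

Step 2
Reactants: 2 but-3-yn-1-yl N,N-diisopropylcarbamate
Product: 4 (3E)-5-hydroxy-3-methylpent-3-en-1-yl N,N-diisopropylcarbamate, via alkenylalane 3 (not isolated)
Conditions: Me3Al (3 equiv), Cp2ZrCl2 (25 mol %), (CH2Cl)2, 0 °C→rt, 12 h; then (CH2O)n (5 equiv), THF, 0 °C→rt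
Reagents that add atoms: trimethylaluminium, C[Al](C)C; paraformaldehyde (formaldehyde unit), C=O
Why: Negishi Zr-catalysed methylalumination adds Me and Al syn with Al at the terminus, which fixes the E trisubstituted olefin, and the alkenyl–Al bond is hydroxymethylated with retention while the hindered carbamate is inert to Me3Al.

Step 3
Reactants: 4 (3E)-5-hydroxy-3-methylpent-3-en-1-yl N,N-diisopropylcarbamate; 5 o-cresol (2 equiv)
Product: 6 (3E)-5-(2-hydroxy-3-methylphenyl)-3-methylpent-3-en-1-yl N,N-diisopropylcarbamate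
Conditions: acidic Al2O3 (Brockmann I), (CH2Cl)2, reflux, 24 h
Reagents that add atoms: none
Why: alumina-promoted dehydrative Friedel–Crafts ortho-allylation, in which the surface-bound phenoxide delivers the primary allyl terminus to the only free ortho position of o-cresol with loss of water from the allylic alcohol and with the E olefin retained.

Step 4
Reactants: 6 (3E)-5-(2-hydroxy-3-methylphenyl)-3-methylpent-3-en-1-yl N,N-diisopropylcarbamate
Product: 7 (3E)-5-{2-[(tert-butyldimethylsilyl)oxy]-3-methylphenyl}-3-methylpent-3-en-1-yl N,N-diisopropylcarbamate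
Conditions: TBSCl (1.5 equiv), imidazole (3 equiv), DMF, 40 °C, 16 h
Reagents that add atoms: tert-butyldimethylsilyl chloride, CC(C)(C)[Si](C)(C)Cl
Why: silylation of the phenol removes the acidic proton before the organolithium step, and the resulting 2,6-disubstituted aryl silyl ether has no ortho hydrogen for directed metalation.

Step 5
Reactants: 8 (5E)-geranylacetone
Product: 10 (5E)-6,10-dimethylundeca-5,9-dien-1-yne, via enol phosphate 9 (not isolated)
Conditions: LDA (1.1 equiv), THF, −78 °C; ClP(O)(OEt)2 (1.15 equiv), −78 °C→rt; LDA (2.3 equiv), −78 °C→rt; aq. NH4Cl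
Reagents that add atoms: none
Why: Negishi methyl ketone-to-alkyne conversion, in which kinetic deprotonation at the methyl group, O-phosphorylation to 9 and LDA-induced elimination give the terminal alkyne without touching the E olefin.

Step 6
Reactants: 10 (5E)-6,10-dimethylundeca-5,9-dien-1-yne
Product: 11 (2E,6E)-2,6-dimethylundeca-2,6-dien-10-yn-1-ol
Conditions: SeO2 (10 mol %), salicylic acid (10 mol %), t-BuOOH (70% aq., 3.5 equiv), CH2Cl2, rt, 24–36 h (stopped at about 70% conversion)
Reagents that add atoms: tert-butyl hydroperoxide (stoichiometric O source), CC(C)(C)OO; selenium dioxide (catalytic O carrier), O=[Se]=O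
Why: Sharpless SeO2/t-BuOOH allylic oxidation (ene reaction then [2,3]-sigmatropic shift) hydroxylates the trans methyl of the more accessible terminal isopropylidene, giving the E allylic alcohol.

Step 7
Reactants: 11 (2E,6E)-2,6-dimethylundeca-2,6-dien-10-yn-1-ol
Product: 12 tert-butyl{[(2E,6E)-2,6-dimethylundeca-2,6-dien-10-yn-1-yl]oxy}dimethylsilane
Conditions: TBSCl (1.2 equiv), imidazole (2 equiv), CH2Cl2, 0 °C→rt
Reagents that add atoms: tert-butyldimethylsilyl chloride, CC(C)(C)[Si](C)(C)Cl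
Why: silylation masks the hydroxyl proton, which would otherwise quench the lithiated carbamate in the coupling step.

Step 8
Reactants: 12 tert-butyl{[(2E,6E)-2,6-dimethylundeca-2,6-dien-10-yn-1-yl]oxy}dimethylsilane
Product: 14 tert-butyldimethyl{[(2E,6E,10E)-2,6,10-trimethyl-11-(4,4,5,5-tetramethyl-1,3,2-dioxaborolan-2-yl)undeca-2,6,10-trien-1-yl]oxy}silane, via alkenylalane 13 (not isolated)
Conditions: Me3Al (2.5 equiv), Cp2ZrCl2 (20 mol %), CH2Cl2, 0 °C→rt, 12 h; then MeOBpin (4 equiv), THF, 0 °C→rt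
Reagents that add atoms: trimethylaluminium, C[Al](C)C; 2-methoxy-4,4,5,5-tetramethyl-1,3,2-dioxaborolane, COB1OC(C)(C)C(C)(C)O1
Why: Negishi Zr-catalysed syn-methylalumination sets the E geometry (B cis to the new methyl) and Al-to-B transmetalation onto the alkoxyboronate occurs with retention, driven by Al–O bond formation.

Step 9
Reactants: 7 (3E)-5-{2-[(tert-butyldimethylsilyl)oxy]-3-methylphenyl}-3-methylpent-3-en-1-yl N,N-diisopropylcarbamate (1.3 equiv); 14 tert-butyldimethyl{[(2E,6E,10E)-2,6,10-trimethyl-11-(4,4,5,5-tetramethyl-1,3,2-dioxaborolan-2-yl)undeca-2,6,10-trien-1-yl]oxy}silane (1.0 equiv)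
Product: 18 (2E,5S,6E,10E,14E)-16-[(tert-butyldimethylsilyl)oxy]-1-{2-[(tert-butyldimethylsilyl)oxy]-3-methylphenyl}-3,7,11,15-tetramethylhexadeca-2,6,10,14-tetraen-5-ol, via lithiated carbamate 15 (not isolated), via boronate complex 16 (not isolated), via allylic boronic ester 17 (not isolated)
Conditions: (+)-sparteine (1.3 equiv), s-BuLi (1.25 equiv), Et2O, −78 °C, 5 h; 14 in Et2O, −78 °C, 1 h, then 35 °C, 2 h; then THF, 2 M NaOH, 30% H2O2, 0 °C, 1 h
Reagents that add atoms: hydrogen peroxide, OO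
Why: Hoppe–Aggarwal lithiation–borylation, in which s-BuLi/(+)-sparteine removes the pro-R α-hydrogen to give the configurationally stable (R)-organolithium 15, borylation proceeds with retention to 16, the alkenyl group migrates from B to C with inversion while the carbamate leaves to form the C5–C6 bond in 17, and C–B oxidation with retention gives the 5S alcohol (expected er about 96:4).

Step 10
Reactants: 18 (2E,5S,6E,10E,14E)-16-[(tert-butyldimethylsilyl)oxy]-1-{2-[(tert-butyldimethylsilyl)oxy]-3-methylphenyl}-3,7,11,15-tetramethylhexadeca-2,6,10,14-tetraen-5-ol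
Product: 19 2-[(2E,5S,6E,10E,14E)-5,16-dihydroxy-3,7,11,15-tetramethylhexadeca-2,6,10,14-tetraen-1-yl]-6-methylphenol
Conditions: TBAF (3 equiv), THF, 0 °C→rt, 3 h
Reagents that add atoms: none
Why: fluoride-mediated desilylation cleaves the aryl and the primary allylic silyl ether together without affecting the olefins or the C5 stereocentre.

Step 11
Reactants: 19 2-[(2E,5S,6E,10E,14E)-5,16-dihydroxy-3,7,11,15-tetramethylhexadeca-2,6,10,14-tetraen-1-yl]-6-methylphenol
Product: 21 2-[(2E,5S,6E,10E,14E)-5,16-dihydroxy-3,7,11,15-tetramethylhexadeca-2,6,10,14-tetraen-1-yl]-6-methylbenzene-1,4-diol, via quinone 20 (not isolated)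
Conditions: Fremy's salt (2.5 equiv), aq. KH2PO4 (0.06 M), acetone/H2O, 0 °C→rt, 2 h; extract; sat. aq. Na2S2O4, Et2O/H2O, Ar, rt, 15 min
Reagents that add atoms: potassium nitrosodisulfonate (Fremy's salt), [K+].[K+].[O]N(S(=O)(=O)[O-])S(=O)(=O)[O-]
Why: Teuber oxidation selectively converts the 2,6-dialkylphenol with a free para position into the p-quinone 20 without touching alcohols or olefins, and dithionite reduces it to the hydroquinone, the C5 stereocentre being untouched.

## Compound list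

1 | but-3-yn-1-ol | C#CCCO | starting material
2 | but-3-yn-1-yl N,N-diisopropylcarbamate | C#CCCOC(=O)N(C(C)C)C(C)C | intermediate
3 | [(1E)-4-(N,N-diisopropylcarbamoyloxy)-2-methylbut-1-en-1-yl]dimethylalane | C[Al](C)/C=C(\C)CCOC(=O)N(C(C)C)C(C)C | intermediate (not isolated)
4 | (3E)-5-hydroxy-3-methylpent-3-en-1-yl N,N-diisopropylcarbamate | OC/C=C(\C)CCOC(=O)N(C(C)C)C(C)C | intermediate
5 | o-cresol (2-methylphenol) | Cc1ccccc1O | starting material
6 | (3E)-5-(2-hydroxy-3-methylphenyl)-3-methylpent-3-en-1-yl N,N-diisopropylcarbamate | Cc1cccc(C/C=C(\C)CCOC(=O)N(C(C)C)C(C)C)c1O | intermediate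
7 | (3E)-5-{2-[(tert-butyldimethylsilyl)oxy]-3-methylphenyl}-3-methylpent-3-en-1-yl N,N-diisopropylcarbamate | Cc1cccc(C/C=C(\C)CCOC(=O)N(C(C)C)C(C)C)c1O[Si](C)(C)C(C)(C)C | intermediate
8 | (5E)-geranylacetone, (5E)-6,10-dimethylundeca-5,9-dien-2-one | CC(=O)CC/C=C(\C)CCC=C(C)C | starting material
9 | diethyl (5E)-6,10-dimethylundeca-1,5,9-trien-2-yl phosphate | C=C(CC/C=C(\C)CCC=C(C)C)OP(=O)(OCC)OCC | intermediate (not isolated)
10 | (5E)-6,10-dimethylundeca-5,9-dien-1-yne | C#CCC/C=C(\C)CCC=C(C)C | intermediate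
11 | (2E,6E)-2,6-dimethylundeca-2,6-dien-10-yn-1-ol | C#CCC/C=C(\C)CC/C=C(\C)CO | intermediate
12 | tert-butyl{[(2E,6E)-2,6-dimethylundeca-2,6-dien-10-yn-1-yl]oxy}dimethylsilane | C#CCC/C=C(\C)CC/C=C(\C)CO[Si](C)(C)C(C)(C)C | intermediate
13 | {(1E,5E,9E)-11-[(tert-butyldimethylsilyl)oxy]-2,6,10-trimethylundeca-1,5,9-trien-1-yl}dimethylalane | C[Al](C)/C=C(\C)CC/C=C(\C)CC/C=C(\C)CO[Si](C)(C)C(C)(C)C | intermediate (not isolated)
14 | tert-butyldimethyl{[(2E,6E,10E)-2,6,10-trimethyl-11-(4,4,5,5-tetramethyl-1,3,2-dioxaborolan-2-yl)undeca-2,6,10-trien-1-yl]oxy}silane | CC1(C)OB(/C=C(\C)CC/C=C(\C)CC/C=C(\C)CO[Si](C)(C)C(C)(C)C)OC1(C)C | intermediate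
15 | [(1R,3E)-5-{2-[(tert-butyldimethylsilyl)oxy]-3-methylphenyl}-1-(N,N-diisopropylcarbamoyloxy)-3-methylpent-3-en-1-yl]lithium, as its (+)-sparteine complex | Cc1cccc(C/C=C(\C)C[C@@H]([Li])OC(=O)N(C(C)C)C(C)C)c1O[Si](C)(C)C(C)(C)C | intermediate (not isolated)
16 | lithium pinacolato borate complex carrying the (1R,3E)-1-(carbamoyloxy)pentenyl group of 15 and the (1E,5E,9E)-trienyl group of 14 on boron | [Li+].Cc1cccc(C/C=C(\C)C[C@H](OC(=O)N(C(C)C)C(C)C)[B-]2(OC(C)(C)C(C)(C)O2)/C=C(\C)CC/C=C(\C)CC/C=C(\C)CO[Si](C)(C)C(C)(C)C)c1O[Si](C)(C)C(C)(C)C | intermediate (not isolated)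
17 | 2-[(2E,5S,6E,10E,14E)-16-[(tert-butyldimethylsilyl)oxy]-1-{2-[(tert-butyldimethylsilyl)oxy]-3-methylphenyl}-3,7,11,15-tetramethylhexadeca-2,6,10,14-tetraen-5-yl]-4,4,5,5-tetramethyl-1,3,2-dioxaborolane | Cc1cccc(C/C=C(\C)C[C@H](B2OC(C)(C)C(C)(C)O2)/C=C(\C)CC/C=C(\C)CC/C=C(\C)CO[Si](C)(C)C(C)(C)C)c1O[Si](C)(C)C(C)(C)C | intermediate (not isolated)
18 | (2E,5S,6E,10E,14E)-16-[(tert-butyldimethylsilyl)oxy]-1-{2-[(tert-butyldimethylsilyl)oxy]-3-methylphenyl}-3,7,11,15-tetramethylhexadeca-2,6,10,14-tetraen-5-ol | Cc1cccc(C/C=C(\C)C[C@H](O)/C=C(\C)CC/C=C(\C)CC/C=C(\C)CO[Si](C)(C)C(C)(C)C)c1O[Si](C)(C)C(C)(C)C | intermediate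
19 | 2-[(2E,5S,6E,10E,14E)-5,16-dihydroxy-3,7,11,15-tetramethylhexadeca-2,6,10,14-tetraen-1-yl]-6-methylphenol | Cc1cccc(C/C=C(\C)C[C@H](O)/C=C(\C)CC/C=C(\C)CC/C=C(\C)CO)c1O | intermediate
20 | 2-[(2E,5S,6E,10E,14E)-5,16-dihydroxy-3,7,11,15-tetramethylhexadeca-2,6,10,14-tetraen-1-yl]-6-methylcyclohexa-2,5-diene-1,4-dione | CC1=CC(=O)C=C(C/C=C(\C)C[C@H](O)/C=C(\C)CC/C=C(\C)CC/C=C(\C)CO)C1=O | intermediate (not isolated)
21 | 2-[(2E,5S,6E,10E,14E)-5,16-dihydroxy-3,7,11,15-tetramethylhexadeca-2,6,10,14-tetraen-1-yl]-6-methylbenzene-1,4-diol (CNP0151872.1) | Cc1cc(O)cc(C/C=C(\C)C[C@H](O)/C=C(\C)CC/C=C(\C)CC/C=C(\C)CO)c1O | target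

## Step count and risks

Total steps: 11 (arene-side fragment 4, chain fragment 4, coupling 1, endgame 2).
Longest linear sequence: 7 steps (steps 1, 2, 3, 4, 9, 10, 11; the other arm, steps 5, 6, 7, 8, 9, 10, 11, is equally long).

Three steps most likely to fail:

**Step 9 (lithiation–borylation).** s-BuLi may instead deprotonate the doubly activated benzylic/allylic CH2 or the allylic CH2 β to the carbamate (which would eliminate), and the hindered trisubstituted alkenyl boronate may form the ate complex or migrate sluggishly. The fallback sets out from 7 and 12 and comes back at 18. Compound 7 is decarbamoylated with LiAlH4 in refluxing THF to (3E)-5-{2-[(tert-butyldimethylsilyl)oxy]-3-methylphenyl}-3-methylpent-3-en-1-ol F1. F1 is oxidised with Dess–Martin periodinane/NaHCO3 in CH2Cl2 at 0 °C to (3E)-5-{2-[(tert-butyldimethylsilyl)oxy]-3-methylphenyl}-3-methylpent-3-enal F2, which is used at once. Alkyne 12 is methylaluminated as in step 8 (via 13) but quenched with I2 to give tert-butyl{[(2E,6E,10E)-11-iodo-2,6,10-trimethylundeca-2,6,10-trien-1-yl]oxy}dimethylsilane F3. An asymmetric Nozaki–Hiyama–Kishi coupling of F2 and F3 (CrCl2, cat. NiCl2, Kishi-type chiral sulfonamide ligand of the enantiomer that gives the 5S carbinol, Et3N, THF, rt) then forms the same C5–C6 bond by reductive union of two electrophiles and gives 18.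

**Step 6 (SeO2 ω-hydroxylation).** The internal trisubstituted olefin is not deactivated, so oxidation at its allylic CH2, over-oxidation to the enal and double oxidation can lower the yield (40–50% expected). The fallback sets out from 10 and comes back at 11, replacing C–H oxidation by terminal-olefin degradation and re-olefination. Terminal-selective bromohydrin formation (NBS, THF/H2O, 0 °C) gives (6E)-3-bromo-2,6-dimethylundec-6-en-10-yn-2-ol F4. K2CO3 in MeOH closes it to 2,2-dimethyl-3-[(3E)-3-methyloct-3-en-7-yn-1-yl]oxirane F5. HIO4·2H2O in THF/Et2O cleaves the epoxide to (4E)-4-methylnon-4-en-8-ynal F6. Wittig olefination with Ph3P=C(CH3)CO2Et in CH2Cl2 gives ethyl (2E,6E)-2,6-dimethylundeca-2,6-dien-10-ynoate F7 with the E geometry set by the stabilised ylide, and DIBAL-H (CH2Cl2, −78 °C) reduces F7 to 11.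

**Step 3 (alumina ortho-allylation).** The Lewis-basic carbamate may bind the alumina or trap the allyl cation intramolecularly, and acid-induced chroman formation or para-allylation may compete. The fallback sets out from 4 (with 5) and comes back at 6, replacing the acid-surface dehydrative alkylation by base-mediated phenoxide C-alkylation. Appel bromination of 4 (CBr4, PPh3, CH2Cl2, 0 °C) gives (3E)-5-bromo-3-methylpent-3-en-1-yl N,N-diisopropylcarbamate F8. The sodium salt of 5 (NaH, toluene), as a contact ion pair in the non-polar solvent, is alkylated by F8 at the ortho carbon at rt to give 6.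

## Further compounds

F1 | step 9 | (3E)-5-{2-[(tert-butyldimethylsilyl)oxy]-3-methylphenyl}-3-methylpent-3-en-1-ol | Cc1cccc(C/C=C(\C)CCO)c1O[Si](C)(C)C(C)(C)C
F2 | step 9 | (3E)-5-{2-[(tert-butyldimethylsilyl)oxy]-3-methylphenyl}-3-methylpent-3-enal | Cc1cccc(C/C=C(\C)CC=O)c1O[Si](C)(C)C(C)(C)C
F3 | step 9 | tert-butyl{[(2E,6E,10E)-11-iodo-2,6,10-trimethylundeca-2,6,10-trien-1-yl]oxy}dimethylsilane | I/C=C(\C)CC/C=C(\C)CC/C=C(\C)CO[Si](C)(C)C(C)(C)C
F4 | step 6 | (6E)-3-bromo-2,6-dimethylundec-6-en-10-yn-2-ol (racemic) | C#CCC/C=C(\C)CCC(Br)C(C)(C)O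
F5 | step 6 | 2,2-dimethyl-3-[(3E)-3-methyloct-3-en-7-yn-1-yl]oxirane (racemic) | C#CCC/C=C(\C)CCC1OC1(C)C
F6 | step 6 | (4E)-4-methylnon-4-en-8-ynal | C#CCC/C=C(\C)CCC=O
F7 | step 6 | ethyl (2E,6E)-2,6-dimethylundeca-2,6-dien-10-ynoate | C#CCC/C=C(\C)CC/C=C(\C)C(=O)OCC
F8 | step 3 | (3E)-5-bromo-3-methylpent-3-en-1-yl N,N-diisopropylcarbamate | BrC/C=C(\C)CCOC(=O)N(C(C)C)C(C)C
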